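Ring A is a pentasubstituted resorcinol in which C4a, the carbon that carries the C4 stereocentre, sits meta to both oxygens (C6, C8) and next to the carboxyl-bearing C8a, a pattern no electrophilic substitution reaches. Ring A is therefore assembled around C4a by disconnecting C4a–C8a, C8–C8a, C6–C7 and C5–C6. One photochemical Wolff rearrangement/ketene–alkyne [2+2]/4π-opening/6π-closure cascade joins ethoxyethyne to an acyclic (E)-alkenyl 2-diazo-3-oxo tert-butyl ester that already holds the (R)-but-3-en-2-yl group, giving the complete benzoate with differentiated oxygens. The vinyl group later becomes C3 and C9, and a closing hydrogenolysis lets the keto acid fold into the hemiketal lactone.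

Key step: step 8

Remark on the precursor: the ester of the diazo compound is tert-butyl, so that the Lewis acid which frees C8–OH also frees the carboxyl group and no di-ortho-substituted benzoate has to be saponified.
Remark on configuration: only C4 is set by reagent control; the hemiketal carbon C3 is assumed to equilibrate by ring–chain tautomerism. L in step 2 is O,O′-[(S)-1,1′-binaphthalene-2,2′-diyl] N,N-bis[(S)-1-(2-methoxyphenyl)ethyl]phosphoramidite; if it delivers the antipode of 4, its enantiomer is used.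
Remark on supply: 4,5-dimethylbenzene-1,3-diol and 3-tert-butoxy-3-oxopropanoic acid are assumed to be catalogue chemicals.

Step 1
Reactants: 1 (E)-but-2-en-1-ol
Product: 2 (E)-but-2-en-1-yl methyl carbonate
Conditions: MeOCOCl, pyridine, CH2Cl2, 0 °C
Reagents that add atoms: methyl chloroformate, COC(=O)Cl
Why: Acylation of a primary allylic alcohol by a chloroformate (carbonate formation) is routine and installs the leaving group for the allylic substitution; no stereocentre is formed.

Step 2
Reactants: 2 (E)-but-2-en-1-yl methyl carbonate; 3 dimethyl malonate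
Product: 4 dimethyl 2-[(2R)-but-3-en-2-yl]propanedioate
Conditions: [Ir(cod)Cl]2 (2 mol %), (Sa,S,S)-L (4 mol %), TBD (8 mol %), THF, rt
Reagents that add atoms: none
Why: Iridium–phosphoramidite asymmetric allylic alkylation of linear alkyl-substituted allyl carbonates by malonate is branched-selective, and the chiral ligand decides which face of the substituted allyl terminus is attacked, which should set the future C4 as R.

Step 3
Reactants: 4 dimethyl 2-[(2R)-but-3-en-2-yl]propanedioate
Product: 6 (3S)-3-methylpent-4-enoic acid, via diacid 5 (not isolated)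
Conditions: KOH, MeOH/H2O, reflux; HCl; neat, 150 °C
Reagents that add atoms: potassium hydroxide, [K+].[OH-]
Why: Saponification and thermal decarboxylation of a monosubstituted malonic acid (malonic ester synthesis) do not touch the β-stereocentre, whose descriptor becomes S only through the changed CIP ranking.

Step 4
Reactants: 6 (3S)-3-methylpent-4-enoic acid; 7 3-tert-butoxy-3-oxopropanoic acid
Product: 9 tert-butyl (5S)-5-methyl-3-oxohept-6-enoate, via acyl imidazolide 8 (not isolated)
Conditions: CDI, THF, rt; then 7, MgCl2, Et3N, MeCN, rt → 40 °C; aq. citric acid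
Reagents that add atoms: none
Why: Masamune–Brooks homologation, in which the acyl imidazolide is C-acylated by the magnesium enolate of the malonate half-ester and decarboxylates to the β-keto ester, is reliable and leaves the remote stereocentre alone.

Step 5
Reactants: 9 tert-butyl (5S)-5-methyl-3-oxohept-6-enoate
Product: 10 tert-butyl (5S)-2-diazo-5-methyl-3-oxohept-6-enoate
Conditions: 4-AcNHC6H4SO2N3, Et3N, MeCN, 0 °C → rt
Reagents that add atoms: 4-acetamidobenzenesulfonyl azide, CC(=O)Nc1ccc(cc1)S(=O)(=O)N=[N+]=[N-]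
Why: Regitz diazo transfer to the doubly activated methylene of a β-keto ester is general and chemoselective.

Step 6
Reactants: 10 tert-butyl (5S)-2-diazo-5-methyl-3-oxohept-6-enoate; 11 acetaldehyde
Product: 12 tert-butyl 4-[(2R)-but-3-en-2-yl]-2-diazo-5-hydroxy-3-oxohexanoate (mixture at C4 and C5)
Conditions: LiN(SiMe3)2, THF, −78 °C; 11; NH4Cl (aq), −78 °C
Reagents that add atoms: none
Why: γ-Deprotonation of 2-diazo-3-oxo esters and aldol addition to aldehydes is an established reaction of this substrate class; the two new centres form unselectively and are erased in step 7.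

Step 7
Reactants: 12 tert-butyl 4-[(2R)-but-3-en-2-yl]-2-diazo-5-hydroxy-3-oxohexanoate
Product: 14 tert-butyl (4E)-4-[(2R)-but-3-en-2-yl]-2-diazo-3-oxohex-4-enoate, via mesylate 13 (not isolated)
Conditions: MsCl, Et3N, CH2Cl2, 0 °C; then DBU, 0 °C → rt
Reagents that add atoms: none
Why: Mesylation and E1cB elimination of a β-hydroxy ketone should give the conjugated enone with the methyl group trans to the acyl group, and the allylic stereocentre is not vinylogously acidic and should persist.

Step 8
Reactants: 14 tert-butyl (4E)-4-[(2R)-but-3-en-2-yl]-2-diazo-3-oxohex-4-enoate; 15 ethoxyethyne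
Product: 20 tert-butyl 2-[(2R)-but-3-en-2-yl]-6-ethoxy-4-hydroxy-3-methylbenzoate, via vinylketene 16 (not isolated), via cyclobutenone 17 (not isolated), via dienylketene 18 (not isolated), via cyclohexadienone 19 (not isolated)
Conditions: hν (300 nm, Pyrex), 15 (4 equiv), degassed toluene, rt; evaporate excess 15; toluene, 90 °C
Reagents that add atoms: none
Why: Proposed new method: light expels N2 from 14 with 1,2-shift of the alkenyl group to the diazo carbon (Wolff rearrangement, C4a–C8a), and the ester-bearing vinylketene 16 should add through its C=C bond to the polarised ynol ether, the alkyne CH bonding to the ketene carbonyl carbon (C6–C7) and the ethoxy-bearing carbon to the ester-bearing carbon (C8–C8a), to give cyclobutenone 17. The closest known reaction type is the photochemical benzannulation of unsaturated diazomethyl ketones with alkoxy- or siloxyalkynes, which has not been shown for a 2-diazo-3-oxo ester whose ketene carries an alkoxycarbonyl group. Ring A is closed on warming by reversible 4π electrocyclic opening of 17 to dienylketene 18 and 6π electrocyclisation (C5–C6) to dienone 19, which tautomerises to the pentasubstituted phenol 20 with C7–H; the four-membered ring is only a relay. No lasting stereocentre is formed, the sp3 centres of 17 and 19 vanish on aromatisation, and the C4 methine is a spectator because its hydrogen is neither enolisable nor part of any pericyclic array. The step needs [2+2] periselectivity over closure through the ester carbonyl oxygen or the alkenyl terminus, and one alkyne orientation; the donor oxygen of 15 fixes the orientation, while the weakly nucleophilic, bulky tert-butyl ester, the non-polar solvent and the excess of 15 are chosen to favour the concerted cycloaddition. The (E) geometry of 14 puts the C5 methyl outward in the 6π transition state, and since cyclobutenone opening is reversible only the dienylketene isomer that can cyclise is drained.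

Step 9
Reactants: 20 tert-butyl 2-[(2R)-but-3-en-2-yl]-6-ethoxy-4-hydroxy-3-methylbenzoate
Product: 21 tert-butyl 2-[(2R)-but-3-en-2-yl]-6-ethoxy-4-methoxy-3-methylbenzoate
Conditions: MeI, K2CO3, acetone, 40 °C
Reagents that add atoms: iodomethane, CI
Why: Williamson O-methylation of the only free phenol (C6–OH) is unambiguous.

Step 10
Reactants: 21 tert-butyl 2-[(2R)-but-3-en-2-yl]-6-ethoxy-4-methoxy-3-methylbenzoate
Product: 22 2-[(2R)-but-3-en-2-yl]-6-hydroxy-4-methoxy-3-methylbenzoic acid
Conditions: BCl3 (4 equiv), CH2Cl2, −78 → 0 °C; H2O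
Reagents that add atoms: none
Why: BCl3 cleaves tert-butyl esters and, through a six-membered boron chelate to the carboxyl group, the alkyl aryl ether ortho to it (chelation-controlled ether cleavage), while the unchelated C6 methyl ether and the monosubstituted alkene are expected to survive at low temperature.

Step 11
Reactants: 22 2-[(2R)-but-3-en-2-yl]-6-hydroxy-4-methoxy-3-methylbenzoic acid
Product: 23 benzyl 6-(benzyloxy)-2-[(2R)-but-3-en-2-yl]-4-methoxy-3-methylbenzoate
Conditions: BnBr, K2CO3, DMF, 50 °C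
Reagents that add atoms: benzyl bromide, BrCc1ccccc1
Why: Double O-alkylation of carboxylate and phenoxide (Williamson-type) installs two groups that leave together in the final hydrogenolysis, and the non-acidic C4–H is safe under carbonate.

Step 12
Reactants: 23 benzyl 6-(benzyloxy)-2-[(2R)-but-3-en-2-yl]-4-methoxy-3-methylbenzoate
Product: 24 benzyl 6-(benzyloxy)-2-[(2S)-3,4-dihydroxybutan-2-yl]-4-methoxy-3-methylbenzoate (mixture at C3)
Conditions: OsO4 (2 mol %), NMO, acetone/H2O, rt
Reagents that add atoms: N-methylmorpholine N-oxide, C[N+]1([O-])CCOCC1; water, O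
Why: Upjohn dihydroxylation of a monosubstituted alkene is reliable and spares arenes and benzyl groups; the C3 carbinol forms as an epimer mixture that does not matter because C3 is oxidised in step 17.

Step 13
Reactants: 25 4,5-dimethylbenzene-1,3-diol
Product: 27 4,6-dihydroxy-2,3-dimethylbenzaldehyde, via iminium chloride 26 (not isolated)
Conditions: POCl3, DMF, MeCN, 0 °C → rt; H2O, 50 °C
Reagents that add atoms: N,N-dimethylformamide, CN(C)C=O; water, O
Why: Vilsmeier–Haack formylation of 5-alkylresorcinols goes para to one hydroxyl and ortho to the other at the position next to the ring methyl, not between the two oxygens, as with orcinol.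

Step 14
Reactants: 27 4,6-dihydroxy-2,3-dimethylbenzaldehyde
Product: 28 4,6-bis(benzyloxy)-2,3-dimethylbenzaldehyde
Conditions: BnBr, K2CO3, DMF, 60 °C
Reagents that add atoms: benzyl bromide, BrCc1ccccc1
Why: Williamson benzylation of both phenols, the chelated one needing gentle heating, gives ethers that are removed at the end by hydrogenolysis.

Step 15
Reactants: 28 4,6-bis(benzyloxy)-2,3-dimethylbenzaldehyde
Product: 29 4,6-bis(benzyloxy)-2,3-dimethylbenzoic acid
Conditions: NaClO2, NaH2PO4, 2-methylbut-2-ene, t-BuOH/H2O, rt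
Reagents that add atoms: sodium chlorite, [Na+].[O-]Cl=O
Why: Pinnick oxidation converts hindered, electron-rich benzaldehydes to the acids, the alkene scavenger removing hypochlorite before it can chlorinate the ring.

Step 16
Reactants: 29 4,6-bis(benzyloxy)-2,3-dimethylbenzoic acid; 24 benzyl 6-(benzyloxy)-2-[(2S)-3,4-dihydroxybutan-2-yl]-4-methoxy-3-methylbenzoate
Product: 31 benzyl 6-(benzyloxy)-2-[(2S)-4-{[4,6-bis(benzyloxy)-2,3-dimethylbenzoyl]oxy}-3-hydroxybutan-2-yl]-4-methoxy-3-methylbenzoate, via acid chloride 30 (not isolated)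
Conditions: 29, (COCl)2, cat. DMF, CH2Cl2, 0 °C → rt, evaporate; then 24, pyridine, cat. DMAP, CH2Cl2, −20 → 0 °C
Reagents that add atoms: none
Why: Esterification through the acid chloride lets the di-ortho-substituted aroyl group discriminate in favour of the primary hydroxyl over the secondary one, which is shielded by the hindered benzylic centre.

Step 17
Reactants: 31 benzyl 6-(benzyloxy)-2-[(2S)-4-{[4,6-bis(benzyloxy)-2,3-dimethylbenzoyl]oxy}-3-hydroxybutan-2-yl]-4-methoxy-3-methylbenzoate
Product: 32 benzyl 6-(benzyloxy)-2-[(2S)-4-{[4,6-bis(benzyloxy)-2,3-dimethylbenzoyl]oxy}-3-oxobutan-2-yl]-4-methoxy-3-methylbenzoate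
Conditions: Dess–Martin periodinane, pyridine, CH2Cl2, 0 °C → rt
Reagents that add atoms: none
Why: Dess–Martin oxidation is fast and near-neutral, so both C3 epimers should converge on one ketone without enolisation toward the C4 stereocentre.

Step 18
Reactants: 32 benzyl 6-(benzyloxy)-2-[(2S)-4-{[4,6-bis(benzyloxy)-2,3-dimethylbenzoyl]oxy}-3-oxobutan-2-yl]-4-methoxy-3-methylbenzoate
Product: 34 [(3R,4S)-3,8-dihydroxy-6-methoxy-4,5-dimethyl-1-oxo-3,4-dihydro-1H-2-benzopyran-3-yl]methyl 4,6-dihydroxy-2,3-dimethylbenzoate, via keto acid 33 (not isolated)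
Conditions: H2 (1 atm), Pd/C (10 wt % Pd), EtOAc, rt
Reagents that add atoms: none
Why: Hydrogenolysis removes all four benzyl groups under neutral conditions and the freed keto acid closes to the six-membered hemiketal lactone by ring–chain tautomerism, C3 being expected to settle as the epimer with axial hydroxyl (anomeric stabilisation) trans to the pseudo-axial C4 methyl, which is the 3R,4S target.

Compound list
1 | (E)-but-2-en-1-ol | C/C=C/CO | starting material
2 | (E)-but-2-en-1-yl methyl carbonate | C/C=C/COC(=O)OC | intermediate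
3 | dimethyl malonate (dimethyl propanedioate) | COC(=O)CC(=O)OC | starting material
4 | dimethyl 2-[(2R)-but-3-en-2-yl]propanedioate | COC(=O)C(C(=O)OC)[C@H](C)C=C | intermediate
5 | 2-[(2R)-but-3-en-2-yl]propanedioic acid (diacid, not isolated) | OC(=O)C(C(=O)O)[C@H](C)C=C | intermediate
6 | (3S)-3-methylpent-4-enoic acid | OC(=O)C[C@H](C)C=C | intermediate
7 | 3-tert-butoxy-3-oxopropanoic acid (mono-tert-butyl malonate) | CC(C)(C)OC(=O)CC(=O)O | starting material
8 | (3S)-1-(1H-imidazol-1-yl)-3-methylpent-4-en-1-one (acyl imidazolide, not isolated) | O=C(C[C@H](C)C=C)n1ccnc1 | intermediate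
9 | tert-butyl (5S)-5-methyl-3-oxohept-6-enoate | CC(C)(C)OC(=O)CC(=O)C[C@H](C)C=C | intermediate
10 | tert-butyl (5S)-2-diazo-5-methyl-3-oxohept-6-enoate | CC(C)(C)OC(=O)C(=[N+]=[N-])C(=O)C[C@H](C)C=C | intermediate
11 | acetaldehyde | CC=O | starting material
12 | tert-butyl 4-[(2R)-but-3-en-2-yl]-2-diazo-5-hydroxy-3-oxohexanoate (mixture at C4 and C5) | CC(O)C([C@H](C)C=C)C(=O)C(=[N+]=[N-])C(=O)OC(C)(C)C | intermediate
13 | tert-butyl 4-[(2R)-but-3-en-2-yl]-2-diazo-5-(methanesulfonyloxy)-3-oxohexanoate (mesylate, not isolated) | CC(OS(C)(=O)=O)C([C@H](C)C=C)C(=O)C(=[N+]=[N-])C(=O)OC(C)(C)C | intermediate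
14 | tert-butyl (4E)-4-[(2R)-but-3-en-2-yl]-2-diazo-3-oxohex-4-enoate | C/C=C(\[C@H](C)C=C)C(=O)C(=[N+]=[N-])C(=O)OC(C)(C)C | intermediate
15 | ethoxyethyne | CCOC#C | starting material
16 | tert-butyl (3E)-3-[(2R)-but-3-en-2-yl]-2-(oxomethylidene)pent-3-enoate (vinylketene, not isolated) | C/C=C(\[C@H](C)C=C)C(=C=O)C(=O)OC(C)(C)C | intermediate
17 | tert-butyl 2-ethoxy-1-[(2E,4R)-4-methylhexa-2,5-dien-3-yl]-4-oxocyclobut-2-ene-1-carboxylate (cyclobutenone, not isolated) | C/C=C(\[C@H](C)C=C)C1(C(=O)OC(C)(C)C)C(=O)C=C1OCC | intermediate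
18 | tert-butyl (2Z)-3-ethoxy-2-[(2E,4R)-4-methylhexa-2,5-dien-3-yl]-5-oxopenta-2,4-dienoate (dienylketene, not isolated) | C/C=C(\[C@H](C)C=C)/C(C(=O)OC(C)(C)C)=C(/OCC)C=C=O | intermediate
19 | tert-butyl 2-[(2R)-but-3-en-2-yl]-6-ethoxy-3-methyl-4-oxocyclohexa-1,5-diene-1-carboxylate (cyclohexadienone, not isolated) | CCOC1=CC(=O)C(C)C([C@H](C)C=C)=C1C(=O)OC(C)(C)C | intermediate
20 | tert-butyl 2-[(2R)-but-3-en-2-yl]-6-ethoxy-4-hydroxy-3-methylbenzoate | CCOc1cc(O)c(C)c([C@H](C)C=C)c1C(=O)OC(C)(C)C | intermediate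
21 | tert-butyl 2-[(2R)-but-3-en-2-yl]-6-ethoxy-4-methoxy-3-methylbenzoate | CCOc1cc(OC)c(C)c([C@H](C)C=C)c1C(=O)OC(C)(C)C | intermediate
22 | 2-[(2R)-but-3-en-2-yl]-6-hydroxy-4-methoxy-3-methylbenzoic acid | COc1cc(O)c(C(=O)O)c([C@H](C)C=C)c1C | intermediate
23 | benzyl 6-(benzyloxy)-2-[(2R)-but-3-en-2-yl]-4-methoxy-3-methylbenzoate | COc1cc(OCc2ccccc2)c(C(=O)OCc2ccccc2)c([C@H](C)C=C)c1C | intermediate
24 | benzyl 6-(benzyloxy)-2-[(2S)-3,4-dihydroxybutan-2-yl]-4-methoxy-3-methylbenzoate (mixture at C3) | COc1cc(OCc2ccccc2)c(C(=O)OCc2ccccc2)c([C@H](C)C(O)CO)c1C | intermediate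
25 | 4,5-dimethylbenzene-1,3-diol | Cc1cc(O)cc(O)c1C | starting material
26 | [(4,6-dihydroxy-2,3-dimethylphenyl)methylidene]dimethylammonium chloride (iminium chloride, not isolated) | C[N+](C)=Cc1c(O)cc(O)c(C)c1C.[Cl-] | intermediate
27 | 4,6-dihydroxy-2,3-dimethylbenzaldehyde | Cc1c(C)c(O)cc(O)c1C=O | intermediate
28 | 4,6-bis(benzyloxy)-2,3-dimethylbenzaldehyde | Cc1c(C)c(OCc2ccccc2)cc(OCc2ccccc2)c1C=O | intermediate
29 | 4,6-bis(benzyloxy)-2,3-dimethylbenzoic acid | Cc1c(C)c(OCc2ccccc2)cc(OCc2ccccc2)c1C(=O)O | intermediate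
30 | 4,6-bis(benzyloxy)-2,3-dimethylbenzoyl chloride (acid chloride, not isolated) | Cc1c(C)c(OCc2ccccc2)cc(OCc2ccccc2)c1C(=O)Cl | intermediate
31 | benzyl 6-(benzyloxy)-2-[(2S)-4-{[4,6-bis(benzyloxy)-2,3-dimethylbenzoyl]oxy}-3-hydroxybutan-2-yl]-4-methoxy-3-methylbenzoate (mixture at C3) | COc1cc(OCc2ccccc2)c(C(=O)OCc2ccccc2)c([C@H](C)C(O)COC(=O)c2c(OCc3ccccc3)cc(OCc3ccccc3)c(C)c2C)c1C | intermediate
32 | benzyl 6-(benzyloxy)-2-[(2S)-4-{[4,6-bis(benzyloxy)-2,3-dimethylbenzoyl]oxy}-3-oxobutan-2-yl]-4-methoxy-3-methylbenzoate | COc1cc(OCc2ccccc2)c(C(=O)OCc2ccccc2)c([C@H](C)C(=O)COC(=O)c2c(OCc3ccccc3)cc(OCc3ccccc3)c(C)c2C)c1C | intermediate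
33 | 2-[(2S)-4-[(4,6-dihydroxy-2,3-dimethylbenzoyl)oxy]-3-oxobutan-2-yl]-6-hydroxy-4-methoxy-3-methylbenzoic acid (keto acid, not isolated) | COc1cc(O)c(C(=O)O)c([C@H](C)C(=O)COC(=O)c2c(O)cc(O)c(C)c2C)c1C | intermediate
34 | [(3R,4S)-3,8-dihydroxy-6-methoxy-4,5-dimethyl-1-oxo-3,4-dihydro-1H-2-benzopyran-3-yl]methyl 4,6-dihydroxy-2,3-dimethylbenzoate | COc1cc(O)c2c(c1C)[C@H](C)[C@](O)(COC(=O)c1c(O)cc(O)c(C)c1C)OC2=O | target

Total step count: 18. Longest linear sequence: 15 (steps 1–12 and 16–18; steps 13–15 make the ring B acid).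

Steps most likely to fail

Step 8. The ester-bearing ketene may be diverted before the cyclobutenone forms, by closure of the ketene–alkyne adduct through the ester carbonyl oxygen or the alkenyl terminus, or by oligomerisation. The fallback leaves the carboxyl carbon out of the annulation and adds it afterwards, using only established reactions; it sets out from 9 and returns at 22. The dianion of 9 (NaH, then n-BuLi, THF) is added to 11 to give tert-butyl 4-[(2R)-but-3-en-2-yl]-5-hydroxy-3-oxohexanoate F1. MsCl/Et3N gives the mesylate tert-butyl 4-[(2R)-but-3-en-2-yl]-5-(methanesulfonyloxy)-3-oxohexanoate F2, which DBU converts to tert-butyl (4E)-4-[(2R)-but-3-en-2-yl]-3-oxohex-4-enoate F3. CF3CO2H cleaves the ester to (4E)-4-[(2R)-but-3-en-2-yl]-3-oxohex-4-enoic acid F4, which loses CO2 on warming to give (3E)-3-[(2R)-but-3-en-2-yl]pent-3-en-2-one F5. Detrifluoroacetylative diazo transfer (LiN(SiMe3)2, CF3CO2CH2CF3; then MsN3, Et3N, H2O) passes through (5E)-5-[(2R)-but-3-en-2-yl]-1,1,1-trifluorohept-5-ene-2,4-dione F6 to (3E)-3-[(2R)-but-3-en-2-yl]-1-diazopent-3-en-2-one F7. Irradiation of F7 with 15 and warming, the established benzannulation of unsaturated diazomethyl ketones, should give 3-[(2R)-but-3-en-2-yl]-5-ethoxy-2-methylphenol F8, and MeI/K2CO3 gives 1-[(2R)-but-3-en-2-yl]-5-ethoxy-3-methoxy-2-methylbenzene F9. NBS (MeCN, 0 °C) brominates para to methoxy and ortho to ethoxy, at the future C8a, to give 2-bromo-3-[(2R)-but-3-en-2-yl]-1-ethoxy-5-methoxy-4-methylbenzene F10. Bromine–lithium exchange (n-BuLi, −78 °C) and CO2 give 2-[(2R)-but-3-en-2-yl]-6-ethoxy-4-methoxy-3-methylbenzoic acid F11, and BCl3 removes the ethyl group next to the carboxyl group to rejoin the route at 22.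

Step 16. Acylation by the hindered aroyl chloride may be slow or unselective, and the free secondary hydroxyl of 24 may lactonise onto the benzyl ester while it waits. The fallback makes the same C9–O bond with the carboxylate as nucleophile; it sets out from 23 and returns at 31, bypassing 24. Epoxidation of 23 (mCPBA, NaHCO3, CH2Cl2) gives benzyl 6-(benzyloxy)-4-methoxy-3-methyl-2-[(1S)-1-(oxiran-2-yl)ethyl]benzoate F12, which is opened at its terminal carbon by acid 29 (cat. Bu4NBr, MeCN, 70 °C) to give 31.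

Step 10. BCl3 or the HCl formed on quenching may hydrochlorinate the alkene, the freed carboxyl group may add to it, or de-ethylation may stall. The fallback moves all Lewis-acid deprotection behind the alkene functionalisation; it sets out from 21 and returns at 34. Dihydroxylation of 21 (OsO4, NMO) gives tert-butyl 2-[(2S)-3,4-dihydroxybutan-2-yl]-6-ethoxy-4-methoxy-3-methylbenzoate F13. Acylation with 30 gives tert-butyl 2-[(2S)-4-{[4,6-bis(benzyloxy)-2,3-dimethylbenzoyl]oxy}-3-hydroxybutan-2-yl]-6-ethoxy-4-methoxy-3-methylbenzoate F14, and Dess–Martin oxidation gives tert-butyl 2-[(2S)-4-{[4,6-bis(benzyloxy)-2,3-dimethylbenzoyl]oxy}-3-oxobutan-2-yl]-6-ethoxy-4-methoxy-3-methylbenzoate F15. One treatment with BCl3 and pentamethylbenzene (CH2Cl2, −78 → 0 °C) then removes both benzyl ethers, the tert-butyl ester and the chelated ethyl ether, and keto acid 33 closes to 34.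

Further compounds
F1 | step 8 | tert-butyl 4-[(2R)-but-3-en-2-yl]-5-hydroxy-3-oxohexanoate | CC(O)C([C@H](C)C=C)C(=O)CC(=O)OC(C)(C)C
F2 | step 8 | tert-butyl 4-[(2R)-but-3-en-2-yl]-5-(methanesulfonyloxy)-3-oxohexanoate | CC(OS(C)(=O)=O)C([C@H](C)C=C)C(=O)CC(=O)OC(C)(C)C
F3 | step 8 | tert-butyl (4E)-4-[(2R)-but-3-en-2-yl]-3-oxohex-4-enoate | C/C=C(\[C@H](C)C=C)C(=O)CC(=O)OC(C)(C)C
F4 | step 8 | (4E)-4-[(2R)-but-3-en-2-yl]-3-oxohex-4-enoic acid | C/C=C(\[C@H](C)C=C)C(=O)CC(=O)O
F5 | step 8 | (3E)-3-[(2R)-but-3-en-2-yl]pent-3-en-2-one | C/C=C(\[C@H](C)C=C)C(C)=O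
F6 | step 8 | (5E)-5-[(2R)-but-3-en-2-yl]-1,1,1-trifluorohept-5-ene-2,4-dione | C/C=C(\[C@H](C)C=C)C(=O)CC(=O)C(F)(F)F
F7 | step 8 | (3E)-3-[(2R)-but-3-en-2-yl]-1-diazopent-3-en-2-one | C/C=C(\[C@H](C)C=C)C(=O)C=[N+]=[N-]
F8 | step 8 | 3-[(2R)-but-3-en-2-yl]-5-ethoxy-2-methylphenol | CCOc1cc(O)c(C)c([C@H](C)C=C)c1
F9 | step 8 | 1-[(2R)-but-3-en-2-yl]-5-ethoxy-3-methoxy-2-methylbenzene | CCOc1cc(OC)c(C)c([C@H](C)C=C)c1
F10 | step 8 | 2-bromo-3-[(2R)-but-3-en-2-yl]-1-ethoxy-5-methoxy-4-methylbenzene | CCOc1cc(OC)c(C)c([C@H](C)C=C)c1Br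
F11 | step 8 | 2-[(2R)-but-3-en-2-yl]-6-ethoxy-4-methoxy-3-methylbenzoic acid | CCOc1cc(OC)c(C)c([C@H](C)C=C)c1C(=O)O
F12 | step 16 | benzyl 6-(benzyloxy)-4-methoxy-3-methyl-2-[(1S)-1-(oxiran-2-yl)ethyl]benzoate | COc1cc(OCc2ccccc2)c(C(=O)OCc2ccccc2)c([C@H](C)C2CO2)c1C
F13 | step 10 | tert-butyl 2-[(2S)-3,4-dihydroxybutan-2-yl]-6-ethoxy-4-methoxy-3-methylbenzoate | CCOc1cc(OC)c(C)c([C@H](C)C(O)CO)c1C(=O)OC(C)(C)C
F14 | step 10 | tert-butyl 2-[(2S)-4-{[4,6-bis(benzyloxy)-2,3-dimethylbenzoyl]oxy}-3-hydroxybutan-2-yl]-6-ethoxy-4-methoxy-3-methylbenzoate | CCOc1cc(OC)c(C)c([C@H](C)C(O)COC(=O)c2c(OCc3ccccc3)cc(OCc3ccccc3)c(C)c2C)c1C(=O)OC(C)(C)C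
F15 | step 10 | tert-butyl 2-[(2S)-4-{[4,6-bis(benzyloxy)-2,3-dimethylbenzoyl]oxy}-3-oxobutan-2-yl]-6-ethoxy-4-methoxy-3-methylbenzoate | CCOc1cc(OC)c(C)c([C@H](C)C(=O)COC(=O)c2c(OCc3ccccc3)cc(OCc3ccccc3)c(C)c2C)c1C(=O)OC(C)(C)C
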